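Numbering follows the target: ring A is the quinone (C1–C4), ring B the benzo ring (C4a–C8a), ring C the trimethoxyphenyl group on C8. Ring A is taken apart into an arylketene (C1, C4, the C4 oxygen) and methoxyacetylene (C2–OMe, C3–H). The 1,3-placed oxygens on C4 and C2 are the signature of that pairing, and closure can only reach C4a because C8, the other ortho carbon of ring B, holds ring C. Irradiating the biaryl diazoketone with the alkyne shifts ring B onto C1, forms C3–C4, C1–C2 and C4–C4a, and delivers the 3-methoxy-1-naphthol in one operation. The precursor is a 2-aryl-3,4-dimethylphenyl diazomethyl ketone made by diazo transfer. Phenol-selective oxidation at C1 completes the quinone.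

Key step: step 6

Assumption: the C8–C1' biaryl axis has no stereodescriptor in the target structure, so no axial control is planned and every biaryl is treated as racemic or freely rotating.

Step 1
Reactants: 1 2,3-dimethylphenol
Product: 3 1-(2-hydroxy-3,4-dimethylphenyl)ethan-1-one, via aryl acetate 2 (not isolated)
Conditions: AcCl (1.1 equiv), neat, rt to 60 °C; then AlCl3 (1.5 equiv), 130 °C; ice/aq. HCl; steam distillation
Reagents that add atoms: acetyl chloride CC(=O)Cl
Why: O-acetylation followed by a Fries rearrangement, in which solvent-free heating (thermodynamic control) moves the acetyl group to the only free ortho carbon, where the product is held as an aluminium chelate, and the hydrogen-bonded ortho-hydroxyketone is purified through its steam volatility.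

Step 2
Reactants: 3 1-(2-hydroxy-3,4-dimethylphenyl)ethan-1-one
Product: 4 6-acetyl-2,3-dimethylphenyl trifluoromethanesulfonate
Conditions: Tf2O (1.2 equiv), pyridine (2 equiv), CH2Cl2, 0 °C to rt
Reagents that add atoms: trifluoromethanesulfonic anhydride O=S(=O)(OS(=O)(=O)C(F)(F)F)C(F)(F)F
Why: O-sulfonylation of a phenol with triflic anhydride is the standard aryl triflate synthesis, and the ketone and the methyl groups are inert to it.

Step 3
Reactants: 4 6-acetyl-2,3-dimethylphenyl trifluoromethanesulfonate; 5 2,4,5-trimethoxyphenylboronic acid (1.5 equiv)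
Product: 6 1-[3,4-dimethyl-2-(2,4,5-trimethoxyphenyl)phenyl]ethan-1-one
Conditions: Pd(OAc)2 (3 mol %), SPhos (6 mol %), K3PO4 (3 equiv), degassed toluene/H2O (10:1), 90 °C
Reagents that add atoms: none
Why: Suzuki–Miyaura coupling, in which the ortho-acetyl group speeds oxidative addition of zerovalent palladium into the hindered C–OTf bond, the bulky electron-rich ligand SPhos suits tri-ortho-substituted biaryls, and the mild phosphate base leaves the methyl ketone alone.

Step 4
Reactants: 6 1-[3,4-dimethyl-2-(2,4,5-trimethoxyphenyl)phenyl]ethan-1-one
Product: 8 2-diazo-1-[3,4-dimethyl-2-(2,4,5-trimethoxyphenyl)phenyl]ethan-1-one, via trifluoroacetyl ketone 7 (not isolated)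
Conditions: LiN(SiMe3)2 (1.1 equiv), THF, −78 °C; CF3CO2CH2CF3 (1.2 equiv); aq. HCl work-up; then MsN3 (1.5 equiv), Et3N (1.5 equiv), H2O (1 equiv), MeCN, rt
Reagents that add atoms: methanesulfonyl azide CS(=O)(=O)N=[N+]=[N-] (its two terminal nitrogens stay in 8); 2,2,2-trifluoroethyl trifluoroacetate FC(F)(F)COC(=O)C(F)(F)F (its CF3CO group stands in 7 only)
Why: Detrifluoroacetylative diazo transfer (a deacylative Regitz-type reaction), in which C-trifluoroacetylation of the methyl group makes it acidic enough for Et3N-mediated transfer of N2 from the sulfonyl azide and the CF3CO group then leaves on the sulfonamide nitrogen; the sequence is standard for aryl methyl ketones and needs neither diazomethane nor an acid chloride that could acylate ring C.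

Step 5
Reactants: 9 chloroacetaldehyde dimethyl acetal (2-chloro-1,1-dimethoxyethane)
Product: 11 methoxyacetylene, via sodium methoxyacetylide 10 (not isolated)
Conditions: NaNH2 (3.1 equiv), liquid NH3, −33 °C; NH3 evaporated; cold sat. aq. NaCl, −70 °C to rt; distilled into a −78 °C trap and kept as a cold ClCH2CH2Cl solution
Reagents that add atoms: none
Why: Twofold base-induced elimination (loss of MeOH and of HCl) is the standard route from chloroacetals to 1-alkoxyalkynes, a third equivalent of amide storing the product as the non-volatile acetylide until cold aqueous protonation releases the alkyne, which boils near room temperature.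

Step 6
Reactants: 8 2-diazo-1-[3,4-dimethyl-2-(2,4,5-trimethoxyphenyl)phenyl]ethan-1-one; 11 methoxyacetylene (4–5 equiv)
Product: 16 3-methoxy-6,7-dimethyl-5-(2,4,5-trimethoxyphenyl)naphthalen-1-ol, via arylketene 12 (not isolated), via cyclobutenone 13 (not isolated), via dienylketene 14 (not isolated), via dienone 15 (not isolated)
Conditions: hν (254 nm, low-pressure Hg lamps, jacketed quartz vessel), degassed ClCH2CH2Cl (0.2 M), 0–5 °C under a dry-ice condenser until N2 evolution ends; then 80 °C
Reagents that add atoms: none
Why: Light expels N2 from 8 and ring B migrates from the carbonyl carbon to the former diazo carbon (photochemical Wolff rearrangement, making C1–C8a) to give arylketene 12, whose electrophilic sp carbon (C4) is attacked by the unsubstituted, electron-rich carbon of 11 (C3) while C2 bonds to C1, so that a (2+2) cycloaddition gives racemic cyclobutenone 13. Strain release then breaks the C1–C4 bond of 13 in a reversible 4π electrocyclic opening to dienylketene 14, of which only the isomer holding ring B cis to the ketene can react further. Ring A is closed by a 6π electrocyclisation that joins C4 to C4a and gives dienone 15, and a proton shift restores ring B and leaves naphthol 16. The closest known reaction type is the Danheiser benzannulation in its diazoketone variant, established for aryl diazomethyl ketones with alkoxy- and siloxyalkynes as a route to 3-oxygenated 1-naphthols. Two selectivities are needed: the orientation of the cycloaddition follows from the donor–acceptor polarity of ynol ether and ketene, and the site of closure is fixed because C8 carries ring C, while the C7 methyl and C2' methoxy groups twist ring C out of plane so that it is a poor internal trap, and excess 11 outruns ketene dimerisation and acylation of 16. The stereocentres at C1 of 13 and at C4a of 15 are transient and are erased, so no stereocontrol is required.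

Step 7
Reactants: 16 3-methoxy-6,7-dimethyl-5-(2,4,5-trimethoxyphenyl)naphthalen-1-ol
Product: 17 2-methoxy-6,7-dimethyl-8-(2,4,5-trimethoxyphenyl)naphthalene-1,4-dione (target)
Conditions: (KSO3)2NO (2.5 equiv), aq. KH2PO4, acetone/H2O, rt
Reagents that add atoms: potassium nitrosodisulfonate [K+].[K+].[O-]S(=O)(=O)N([O])S(=O)(=O)[O-]
Why: Teuber oxidation, in which one nitrosodisulfonate radical abstracts the naphthol hydrogen and a second couples through its oxygen at C1, the para carbon of highest spin density, before imidodisulfonate is lost, whereas the fully etherified ring C has no O–H and is spared, as it would not be by an electron-transfer oxidant such as (NH4)2Ce(NO3)6.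

Compound list
1 | 2,3-dimethylphenol | Cc1cccc(O)c1C | starting material
2 | 2,3-dimethylphenyl acetate | CC(=O)Oc1cccc(C)c1C | intermediate
3 | 1-(2-hydroxy-3,4-dimethylphenyl)ethan-1-one | CC(=O)c1ccc(C)c(C)c1O | intermediate
4 | 6-acetyl-2,3-dimethylphenyl trifluoromethanesulfonate | CC(=O)c1ccc(C)c(C)c1OS(=O)(=O)C(F)(F)F | intermediate
5 | 2,4,5-trimethoxyphenylboronic acid | COc1cc(OC)c(B(O)O)cc1OC | starting material
6 | 1-[3,4-dimethyl-2-(2,4,5-trimethoxyphenyl)phenyl]ethan-1-one | CC(=O)c1ccc(C)c(C)c1-c1cc(OC)c(OC)cc1OC | intermediate
7 | 4,4,4-trifluoro-1-[3,4-dimethyl-2-(2,4,5-trimethoxyphenyl)phenyl]butane-1,3-dione | O=C(CC(=O)C(F)(F)F)c1ccc(C)c(C)c1-c1cc(OC)c(OC)cc1OC | intermediate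
8 | 2-diazo-1-[3,4-dimethyl-2-(2,4,5-trimethoxyphenyl)phenyl]ethan-1-one | [N-]=[N+]=CC(=O)c1ccc(C)c(C)c1-c1cc(OC)c(OC)cc1OC | intermediate
9 | chloroacetaldehyde dimethyl acetal | COC(CCl)OC | starting material
10 | sodium methoxyacetylide | COC#[C-].[Na+] | intermediate
11 | methoxyacetylene | COC#C | intermediate
12 | 2-[3,4-dimethyl-2-(2,4,5-trimethoxyphenyl)phenyl]ethen-1-one (arylketene) | O=C=Cc1ccc(C)c(C)c1-c1cc(OC)c(OC)cc1OC | intermediate
13 | 4-[3,4-dimethyl-2-(2,4,5-trimethoxyphenyl)phenyl]-3-methoxycyclobut-2-en-1-one (racemic) | O=C1C=C(OC)C1c1ccc(C)c(C)c1-c1cc(OC)c(OC)cc1OC | intermediate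
14 | (3E)-4-[3,4-dimethyl-2-(2,4,5-trimethoxyphenyl)phenyl]-3-methoxybuta-1,3-dien-1-one (aryl cis to the ketene arm) | O=C=C/C(OC)=C\c1ccc(C)c(C)c1-c1cc(OC)c(OC)cc1OC | intermediate
15 | 3-methoxy-6,7-dimethyl-5-(2,4,5-trimethoxyphenyl)naphthalen-1(8aH)-one (racemic) | O=C1C=C(OC)C=C2C1C=C(C)C(C)=C2c1cc(OC)c(OC)cc1OC | intermediate
16 | 3-methoxy-6,7-dimethyl-5-(2,4,5-trimethoxyphenyl)naphthalen-1-ol | COc1cc(O)c2cc(C)c(C)c(-c3cc(OC)c(OC)cc3OC)c2c1 | intermediate
17 | 2-methoxy-6,7-dimethyl-8-(2,4,5-trimethoxyphenyl)naphthalene-1,4-dione | COC1=CC(=O)c2cc(C)c(C)c(-c3cc(OC)c(OC)cc3OC)c2C1=O | target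

Total step count: 7. Longest linear sequence: 6 (steps 1, 2, 3, 4, 6, 7).

Steps most likely to fail

Step 6. The electron-rich biaryl and the growing naphthol may absorb the light and undergo secondary photochemistry. The ketene may also be lost to dimerisation, to acylation of the product, or to attack by ring C before the alkyne captures it. The fallback sets out from 8 and makes the ketene without light.
- A silver-catalysed Wolff rearrangement in wet dioxane (AgO2CPh, Et3N; Arndt–Eistert homologation) should give [3,4-dimethyl-2-(2,4,5-trimethoxyphenyl)phenyl]acetic acid F1.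
- (COCl)2 with catalytic DMF in CH2Cl2 at 0 °C should convert it into [3,4-dimethyl-2-(2,4,5-trimethoxyphenyl)phenyl]acetyl chloride F2, which is used at once.
- Slow addition of F2 to Et3N and excess 11 in Et2O at 0 °C generates 12 by dehydrochlorination at a low stationary concentration.
- The cycloadduct 13 is isolated and heated in toluene, so that cycloaddition and rearrangement can be optimised separately. The sequence passes through 14 and 15 and comes back to the route at 16.

Step 3. Protodeboronation of the electron-rich boronic acid and hydrolysis of the triflate may outpace the hindered transmetalation. The fallback sets out from 4 and replaces boron by zinc in a base-free, anhydrous Negishi coupling.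
- Commercial 1-bromo-2,4,5-trimethoxybenzene and n-BuLi in THF at −78 °C should give (2,4,5-trimethoxyphenyl)lithium F3.
- ZnCl2 converts it into (2,4,5-trimethoxyphenyl)zinc chloride F4.
- F4 tolerates the ketone and is coupled with 4 using Pd(OAc)2 and RuPhos in THF at 60 °C, coming back to the route at 6.

Step 7. Ring C shields C1 from the peri position, so the bulky nitrosodisulfonate radical may couple at the open C3 next to the hydroxyl, which amounts to ortho instead of para oxidation. The fallback sets out from 16 and uses dye-sensitised photooxygenation (O2, tetraphenylporphyrin, visible light, CH2Cl2, 0 °C).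
- Singlet oxygen adds across C1 and C4 in a (4+2) sense, so the new oxygen can only arrive at C1.
- This should give racemic 4-hydroperoxy-3-methoxy-6,7-dimethyl-5-(2,4,5-trimethoxyphenyl)naphthalen-1(4H)-one F5.
- Loss of water from F5, spontaneous or on silica, comes back to the route at 17.

Further compounds
F1 | step 6 | [3,4-dimethyl-2-(2,4,5-trimethoxyphenyl)phenyl]acetic acid | OC(=O)Cc1ccc(C)c(C)c1-c1cc(OC)c(OC)cc1OC
F2 | step 6 | [3,4-dimethyl-2-(2,4,5-trimethoxyphenyl)phenyl]acetyl chloride | ClC(=O)Cc1ccc(C)c(C)c1-c1cc(OC)c(OC)cc1OC
F3 | step 3 | (2,4,5-trimethoxyphenyl)lithium | [Li]c1cc(OC)c(OC)cc1OC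
F4 | step 3 | (2,4,5-trimethoxyphenyl)zinc chloride | Cl[Zn]c1cc(OC)c(OC)cc1OC
F5 | step 7 | 4-hydroperoxy-3-methoxy-6,7-dimethyl-5-(2,4,5-trimethoxyphenyl)naphthalen-1(4H)-one (racemic) | COC1=CC(=O)c2cc(C)c(C)c(-c3cc(OC)c(OC)cc3OC)c2C1OO
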